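**Retrosynthetic overview**

1. Pentaalbaspidin BBBBB ⇒ central phlorbutyrophenone ring (two free ring carbons) + 2 × two-ring sulfide "cap–CH2–ring B–CH2SMe"; each CH2SMe arm is unmasked (S-methylation, loss of Me2S) to an ortho-quinone methide.
2. Two-ring sulfide ⇒ butyrylfilicinic acid (cap) + symmetric 3,5-bis(methylthiomethyl)phlorbutyrophenone, one arm activated.
3. Key disconnection: both ring–CH2 bonds of the bis-sulfide, made by a double sulfonium-ylide [2,3]-shift on phlorbutyrophenone. The O-sulfonium-activated phenol carbon (an enolonium-type acceptor) takes up the carbanionic ylide carbon of dimethyl sulfide, so two donor carbons are joined by polarity reversal. All four bridging carbons of the target come from this step.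
4. Monomers: phlorbutyrophenone ⇐ phloroglucinol + butanoyl chloride; cap ⇐ dearomatising gem-dimethylation of phlorbutyrophenone.
5. Rings: none is built. All five six-membered rings are the phloroglucinol nucleus; the two terminal ones are dearomatised at the monomer stage, then bridges are added cap–ring B first, ring B–central ring last.

Assumption: the target has no stereocentre or other stereogenic element (it is achiral), so there is no enantiomer to select; it is made as the enol tautomer drawn. Tautomers and conjugate acids or bases of a listed compound (sulfonium ylides, dienone forms) are not numbered separately.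

**Route**

Step 1
Reactants: 1 phloroglucinol (benzene-1,3,5-triol); 2 butanoyl chloride
Product: 3 phlorbutyrophenone [1-(2,4,6-trihydroxyphenyl)butan-1-one]
Conditions: AlCl3 (3.5 equiv), PhNO2, 2 (1.05 equiv), rt → 60 °C; ice/aq HCl
Reagents that add atoms: none
Why: Friedel–Crafts acylation of the very electron-rich triol stops after one acyl group because the chelated aryl ketone deactivates the ring; no stereocentre is formed.

Step 2
Reactants: 3 phlorbutyrophenone
Product: 5 butyrylfilicinic acid (2-butanoyl-3,5-dihydroxy-6,6-dimethylcyclohexa-2,4-dien-1-one), via C-monomethyl ketone 4 (not isolated)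
Conditions: NaOMe (3.2 equiv), MeI (2.3 equiv), MeOH, 0 °C → rt; aq HCl; chromatography
Reagents that add atoms: iodomethane, CI
Why: Double C-alkylation of the ambident phloroglucinolate at the same ring carbon (the second methylation dearomatises) is the established way to acylfilicinic acids; the new quaternary carbon carries two identical methyl groups, so it is not a stereocentre.

Step 3
Reactants: 3 phlorbutyrophenone
Product: 9 bis-sulfide 1-[2,4,6-trihydroxy-3,5-bis(methylsulfanylmethyl)phenyl]butan-1-one, via aryloxysulfonium chloride 6 (not isolated), via mono-sulfide 7 (not isolated), via second aryloxysulfonium chloride 8 (not isolated)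
Conditions: Me2S (1.3 equiv)/NCS (1.2 equiv), CH2Cl2–THF, −25 °C; then Et3N (1.3 equiv), −25 → 0 °C; second identical cycle in the same flask
Reagents that add atoms: dimethyl sulfide, CSC
Why: Proposed new method: O-sulfonium formation with the Corey–Kim reagent reverses the polarity of the phenol so that its ortho carbon accepts the carbanionic ylide carbon in a [2,3]-sigmatropic shift, and rearomatisation leaves an ArCH2SMe group, done twice to make both ring–CH2 bonds of 9 from two normally nucleophilic carbons; the closest known reaction is the Gassman ortho-methylthiomethylation of simple phenols (Me2S/NCS, then Et3N), here extended to a double reaction on an acylphloroglucinol, and no stereocentre is formed.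

Step 4
Reactants: 9 bis-sulfide (2.5 equiv); 5 butyrylfilicinic acid (1.2 equiv)
Product: 12 two-ring sulfide 2-butanoyl-4-{[3-butanoyl-2,4,6-trihydroxy-5-(methylsulfanylmethyl)phenyl]methyl}-3,5-dihydroxy-6,6-dimethylcyclohexa-2,4-dien-1-one, via mono-sulfonium triflate 10 (not isolated), via ortho-quinone methide 11 (not isolated)
Conditions: MeOTf (1.0 equiv), CH2Cl2, −40 → 0 °C; then 5, Et3N (2.5 equiv), MeCN, 0 °C → rt; excess 9 recovered
Reagents that add atoms: none
Why: S-methylation turns one thioether arm into a leaving group, Et3N triggers 1,4-elimination of Me2S to ortho-quinone methide 11, and the soft filicinate carbon traps it by Michael addition and rearomatisation (the sulfonium counterpart of the Mannich-methiodide coupling), while limiting MeOTf against excess symmetric 9 keeps the second arm intact; no stereocentre is formed.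

Step 5
Reactants: 12 two-ring sulfide (2.1 equiv); 3 phlorbutyrophenone (1.0 equiv)
Product: 16 pentaalbaspidin BBBBB, via sulfonium triflate 13 (not isolated), via ortho-quinone methide 14 (not isolated), via three-ring mono-adduct 15 (not isolated)
Conditions: MeOTf (2.1 equiv), CH2Cl2, −40 → 0 °C; then 3, Et3N (4.5 equiv), MeCN, 0 °C → rt; AcOH quench
Reagents that add atoms: none
Why: Two successive ortho-quinone methide Michael additions with rearomatisation at the two free ring carbons of 3 give the symmetric pentamer, since 14 has no free ring CH and cannot self-condense and 3 is exactly difunctional; the product is achiral, so no stereocentre has to be set.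

**Compound list**

1 | phloroglucinol (benzene-1,3,5-triol) | Oc1cc(O)cc(O)c1 | starting material
2 | butanoyl chloride | CCCC(=O)Cl | starting material
3 | phlorbutyrophenone, 1-(2,4,6-trihydroxyphenyl)butan-1-one | CCCC(=O)c1c(O)cc(O)cc1O | intermediate
4 | C-monomethyl ketone, 1-(2,4,6-trihydroxy-3-methylphenyl)butan-1-one (not isolated) | CCCC(=O)c1c(O)cc(O)c(C)c1O | intermediate
5 | butyrylfilicinic acid, 2-butanoyl-3,5-dihydroxy-6,6-dimethylcyclohexa-2,4-dien-1-one | CCCC(=O)C1=C(O)C=C(O)C(C)(C)C1=O | intermediate
6 | (4-butanoyl-3,5-dihydroxyphenoxy)dimethylsulfonium chloride (not isolated) | CCCC(=O)c1c(O)cc(O[S+](C)C)cc1O.[Cl-] | intermediate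
7 | mono-sulfide, 1-[2,4,6-trihydroxy-3-(methylsulfanylmethyl)phenyl]butan-1-one (not isolated) | CCCC(=O)c1c(O)cc(O)c(CSC)c1O | intermediate
8 | [4-butanoyl-3,5-dihydroxy-2-(methylsulfanylmethyl)phenoxy]dimethylsulfonium chloride (not isolated) | CCCC(=O)c1c(O)cc(O[S+](C)C)c(CSC)c1O.[Cl-] | intermediate
9 | bis-sulfide, 1-[2,4,6-trihydroxy-3,5-bis(methylsulfanylmethyl)phenyl]butan-1-one | CCCC(=O)c1c(O)c(CSC)c(O)c(CSC)c1O | intermediate
10 | {[3-butanoyl-2,4,6-trihydroxy-5-(methylsulfanylmethyl)phenyl]methyl}dimethylsulfonium triflate (not isolated) | CCCC(=O)c1c(O)c(CSC)c(O)c(C[S+](C)C)c1O.[O-]S(=O)(=O)C(F)(F)F | intermediate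
11 | ortho-quinone methide, 4-butanoyl-3,5-dihydroxy-6-methylidene-2-(methylsulfanylmethyl)cyclohexa-2,4-dien-1-one (not isolated) | CCCC(=O)C1=C(O)C(=C)C(=O)C(CSC)=C1O | intermediate
12 | two-ring sulfide, 2-butanoyl-4-{[3-butanoyl-2,4,6-trihydroxy-5-(methylsulfanylmethyl)phenyl]methyl}-3,5-dihydroxy-6,6-dimethylcyclohexa-2,4-dien-1-one | CCCC(=O)c1c(O)c(CSC)c(O)c(CC2=C(O)C(C)(C)C(=O)C(C(=O)CCC)=C2O)c1O | intermediate
13 | S,S-dimethylsulfonium triflate of 12 (SMe arm converted to CH2S+Me2; not isolated) | CCCC(=O)c1c(O)c(C[S+](C)C)c(O)c(CC2=C(O)C(C)(C)C(=O)C(C(=O)CCC)=C2O)c1O.[O-]S(=O)(=O)C(F)(F)F | intermediate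
14 | ortho-quinone methide from 13 (ring B as 6-methylidene-cyclohexa-2,4-dienone, cap attached through CH2; not isolated) | CCCC(=O)C1=C(O)C(=C)C(=O)C(CC2=C(O)C(C)(C)C(=O)C(C(=O)CCC)=C2O)=C1O | intermediate
15 | three-ring mono-adduct, cap–CH2–ring B–CH2–phlorbutyrophenone with one free ring CH (not isolated) | CCCC(=O)c1c(O)cc(O)c(Cc2c(O)c(CC3=C(O)C(C)(C)C(=O)C(C(=O)CCC)=C3O)c(O)c(C(=O)CCC)c2O)c1O | intermediate
16 | pentaalbaspidin BBBBB (achiral) | CCCC(=O)C1=C(O)C(Cc2c(O)c(Cc3c(O)c(Cc4c(O)c(CC5=C(O)C(C)(C)C(=O)C(C(=O)CCC)=C5O)c(O)c(C(=O)CCC)c4O)c(O)c(C(=O)CCC)c3O)c(O)c(C(=O)CCC)c2O)=C(O)C(C)(C)C1=O | target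

**Step count and risks**

Total step count: 5. Longest linear sequence: 4 steps (1 → 3 → 9 → 12 → 16; the branch 3 → 5 joins at step 4).

Steps most likely to fail:

Step 3 (double sulfonium-ylide shift). The ring carbon of 3 may attack sulfur directly and give a stable C-sulfonium ylide. The ylide may also collapse to an O–CH2SMe ether, or the second shift may go to the already substituted carbon and give a dienone. The fallback sets out from 3 and comes back at 9. It gives up the sigmatropic delivery and C-alkylates 3 twice with the free thionium ion MeS+=CH2, generated from chloromethyl methyl sulfide (2.2 equiv) with ZnCl2 in CH2Cl2–MeNO2 at 0 °C (Friedel–Crafts thiomethylation). Mono-sulfide 7 is passed on the way, and no compound outside the list is made (F0).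

Step 4 (mono-activation of the symmetric bis-sulfide and coupling with the cap). Activation of both arms gives the cap–ring–cap trimer, and excess 9 has to be recycled. The fallback sets out from 5 and from mono-sulfide 7 (isolated by stopping step 3 after the first cycle) and comes back at 12. The roles are reversed so that no symmetric bis-electrophile is needed. 5 is aminomethylated with dimethylmethylideneammonium iodide in MeCN to the Mannich base 2-butanoyl-4-[(dimethylamino)methyl]-3,5-dihydroxy-6,6-dimethylcyclohexa-2,4-dien-1-one F1. Heating F1 with 7 in dioxane at 80 °C releases the methylidene triketone 2-butanoyl-3-hydroxy-6,6-dimethyl-4-methylidenecyclohex-2-ene-1,5-dione F2. The single free ring carbon of 7 traps F2 to give 12, with its thioether arm untouched.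

Step 5 (double end coupling). The second alkylation may stall at 15. Base can also scramble methylene bridges (retro-Michael exchange between rings), and the sulfonium salt can transfer methyl to enolate oxygen. The fallback sets out from 12 and comes back at 16. The thioether of 12 is oxidised with KHSO5 (as 2KHSO5·KHSO4·K2SO4) in MeOH–H2O at 0 °C to the bench-stable sulfone of 12 (SMe replaced by SO2Me) F3. With K2CO3 in aqueous MeCN at rt, F3 loses methanesulfinate to give 14 with no alkylating agent present. The coupling is then staged: 14 is first reacted with excess 3 to isolated 15, and 15 is reacted with a second portion of F3 to give 16.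

**Further compounds**

F0 | step 3 | none | none
F1 | step 4 | 2-butanoyl-4-[(dimethylamino)methyl]-3,5-dihydroxy-6,6-dimethylcyclohexa-2,4-dien-1-one | CCCC(=O)C1=C(O)C(CN(C)C)=C(O)C(C)(C)C1=O
F2 | step 4 | 2-butanoyl-3-hydroxy-6,6-dimethyl-4-methylidenecyclohex-2-ene-1,5-dione | CCCC(=O)C1=C(O)C(=C)C(=O)C(C)(C)C1=O
F3 | step 5 | sulfone of 12, 2-butanoyl-4-{[3-butanoyl-2,4,6-trihydroxy-5-(methylsulfonylmethyl)phenyl]methyl}-3,5-dihydroxy-6,6-dimethylcyclohexa-2,4-dien-1-one | CCCC(=O)c1c(O)c(CS(C)(=O)=O)c(O)c(CC2=C(O)C(C)(C)C(=O)C(C(=O)CCC)=C2O)c1O
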